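**Plan**

- Retrosynthesis: in the trione ring, two bonds are cut together. One joins the side-chain-bearing ring carbon to a flanking carbonyl carbon; the other joins the adjacent CMe2 carbon to the central ketone carbon. This excises one O=C–CMe2 (isobutyryl) unit and leaves an aryl isobutyrate plus a 2,2-dimethyl-3-oxo ester. The ester C–O bond, the aryl–CH bond, the enone C=C bond and the aryl–C(=O) bond are cut next.
- Enabling feature: the cyclohexane-1,3,5-trione ring has two quaternary CMe2 carbons around its central ketone and only one enolisable carbon, so it is a β-keto ester with one isobutyryl unit stitched in. The phenol oxygen ortho to the benzylic CH is three atoms from that enolisable carbon and can deliver the isobutyryl group through a six-membered ring.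
- Forward: acylphloroglucinol 3 (step 1) and enone 7 (steps 2 and 3) are joined by a conjugate Friedel–Crafts addition (step 4). The phenol para to the aryl ketone is esterified (step 5). The trione ring is formed last, in one pot, by O-to-C acyl shift and Dieckmann closure (step 6). The aromatic ring is bought and no protecting group is used.
- Stereochemistry: the single stereocentre is set by catalyst control in step 4. Step 6 does not touch it and funnels both epimers at the transiently acylated carbon into the planar enol.

Key step: step 6

Assumption: 8, 10 and 11 are drawn as open keto phenols; any cyclic hemiketal between the chain ketone and a neighbouring phenol is taken to open under the basic conditions of steps 5 and 6.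

**Step 1**
Reactants: 1 2-methylbenzene-1,3,5-triol; 2 3-phenylpropanoic acid
Product: 3 1-(2,4,6-trihydroxy-3-methylphenyl)-3-phenylpropan-1-one
Conditions: BF3·OEt2 (solvent), 90 °C; then aq NaOAc, 25 °C
Reagents that add atoms: none
Why: Friedel–Crafts acylation of a phloroglucinol by a carboxylic acid in BF3·OEt2; the two free ring positions of 1 are equivalent and the new ketone deactivates the ring toward a second acylation.

**Step 2**
Reactants: 4 methyl 2,2-dimethyl-3-oxobutanoate; 5 3-methylbutanal
Product: 6 methyl 5-hydroxy-2,2,7-trimethyl-3-oxooctanoate (racemic)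
Conditions: LiN(iPr)2 (1.05 equiv), THF, −78 °C; then 5; then 1 M HCl
Reagents that add atoms: none
Why: Directed aldol addition; the acetyl methyl group is the only enolisable position of 4 because the other α-carbon is quaternary, and the racemic carbinol centre is removed in step 3.

**Step 3**
Reactants: 6 methyl 5-hydroxy-2,2,7-trimethyl-3-oxooctanoate
Product: 7 methyl (E)-2,2,7-trimethyl-3-oxooct-4-enoate
Conditions: TsOH·H2O (5 mol %), toluene, reflux, Dean–Stark trap
Reagents that add atoms: none
Why: Acid-catalysed dehydration of a β-hydroxy ketone (aldol condensation) should give the conjugated E-enone as the thermodynamic isomer.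

**Step 4**
Reactants: 3 1-(2,4,6-trihydroxy-3-methylphenyl)-3-phenylpropan-1-one; 7 methyl (E)-2,2,7-trimethyl-3-oxooct-4-enoate
Product: 8 methyl (5R)-2,2,7-trimethyl-3-oxo-5-[2,4,6-trihydroxy-3-methyl-5-(3-phenylpropanoyl)phenyl]octanoate
Conditions: quinidine- or quinine-derived squaramide catalyst (from the 9-amino-9-deoxy-epi-alkaloid and 3,5-bis(trifluoromethyl)aniline, 10 mol %, one pseudoenantiomer as required for (5R)-8), CH2Cl2, 0 °C
Reagents that add atoms: none
Why: Enantioselective Friedel–Crafts-type Michael addition of a phenol to an enone under bifunctional amine–squaramide catalysis: the quinuclidine nitrogen deprotonates the acidic phenol para to the ketone, the squaramide N–H bonds hold the 1,3-dicarbonyl unit of 7, and the only free ring carbon of 3 adds to one face of the E-enone within the ion pair to set the benzylic centre as R (the sense of induction is to be established in a first test).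

**Step 5**
Reactants: 8 methyl (5R)-2,2,7-trimethyl-3-oxo-5-[2,4,6-trihydroxy-3-methyl-5-(3-phenylpropanoyl)phenyl]octanoate; 9 2-methylpropanoyl chloride
Product: 10 methyl (5R)-5-[4,6-dihydroxy-3-methyl-2-(2-methylpropanoyloxy)-5-(3-phenylpropanoyl)phenyl]-2,2,7-trimethyl-3-oxooctanoate
Conditions: 9 (1.05 equiv), iPr2NEt (1.1 equiv), CH2Cl2, −20 → 0 °C
Reagents that add atoms: none
Why: Site-selective O-acylation (ester formation): the phenol para to the aryl ketone is the most acidic and the only one not tied to the carbonyl by a hydrogen bond, so one equivalent of acyl chloride should esterify it alone.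

**Step 6**
Reactants: 10 methyl (5R)-5-[4,6-dihydroxy-3-methyl-2-(2-methylpropanoyloxy)-5-(3-phenylpropanoyl)phenyl]-2,2,7-trimethyl-3-oxooctanoate
Product: 12 (S)-3-hydroxy-4,4,6,6-tetramethyl-2-{3-methyl-1-[2,4,6-trihydroxy-3-methyl-5-(3-phenylpropanoyl)phenyl]butyl}cyclohex-2-ene-1,5-dione (the target), via C-acylated β-diketone 11 (not isolated)
Conditions: LiN(SiMe3)2 (3.1 equiv), THF (0.02 M), −78 → −20 °C; then KOtBu (3 equiv), 0 → 40 °C; then cold 1 M HCl to pH 3
Reagents that add atoms: none
Why: Proposed new method: LiN(SiMe3)2 turns the two chelated phenols into phenoxides and enolises the C3 ketone toward C4 (C2 is quaternary); the C4 enolate carbon attacks the isobutyrate carbonyl on the neighbouring phenol oxygen through a six-membered chroman-2-olate (6-(enolexo)-exo-trig), which collapses to the phenoxide and β-diketone 11, an O-to-C acyl shift whose closest known type is the Baker–Venkataraman rearrangement. KOtBu then reversibly deprotonates the isopropyl methine of the diketonate, and this carbon closes the trione ring on the methyl ester (6-(enolendo)-exo-trig, Dieckmann condensation, the closure known from the alkoxide-catalysed trimerisation of dimethylketene and from Dieckmann routes to syncarpic acid); loss of methoxide and deprotonation of the triketone drive the sequence. No new stereocentre remains, since both C4 epimers of 11 converge on the planar enol carbon of 12; the benzylic centre is untouched and its descriptor changes from R to S only because the ring carbon now outranks the aryl carbon. The step needs site selectivity between two enolisable ketones and C- over O-acylation: the only ester sits para to the aryl ketone, out of reach of that enolate, and within a six-membered transition state of the wanted carbon, whereas O-acylation would need an eight-membered one. The polyanionic course is modelled on the C-acylation of lithium polyanions of polyhydroxyacetophenones.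

**Compound list**

1 | 2-methylbenzene-1,3,5-triol (2-methylphloroglucinol) | Cc1c(O)cc(O)cc1O | starting material
2 | 3-phenylpropanoic acid | OC(=O)CCc1ccccc1 | starting material
3 | 1-(2,4,6-trihydroxy-3-methylphenyl)-3-phenylpropan-1-one | Cc1c(O)cc(O)c(C(=O)CCc2ccccc2)c1O | intermediate
4 | methyl 2,2-dimethyl-3-oxobutanoate | CC(=O)C(C)(C)C(=O)OC | starting material
5 | 3-methylbutanal | CC(C)CC=O | starting material
6 | methyl 5-hydroxy-2,2,7-trimethyl-3-oxooctanoate (racemic) | CC(C)CC(O)CC(=O)C(C)(C)C(=O)OC | intermediate
7 | methyl (E)-2,2,7-trimethyl-3-oxooct-4-enoate | CC(C)C/C=C/C(=O)C(C)(C)C(=O)OC | intermediate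
8 | methyl (5R)-2,2,7-trimethyl-3-oxo-5-[2,4,6-trihydroxy-3-methyl-5-(3-phenylpropanoyl)phenyl]octanoate | Cc1c(O)c(C(=O)CCc2ccccc2)c(O)c([C@H](CC(C)C)CC(=O)C(C)(C)C(=O)OC)c1O | intermediate
9 | 2-methylpropanoyl chloride (isobutyryl chloride) | CC(C)C(Cl)=O | starting material
10 | methyl (5R)-5-[4,6-dihydroxy-3-methyl-2-(2-methylpropanoyloxy)-5-(3-phenylpropanoyl)phenyl]-2,2,7-trimethyl-3-oxooctanoate | Cc1c(O)c(C(=O)CCc2ccccc2)c(O)c([C@H](CC(C)C)CC(=O)C(C)(C)C(=O)OC)c1OC(=O)C(C)C | intermediate
11 | methyl (5R)-2,2,7-trimethyl-4-(2-methylpropanoyl)-3-oxo-5-[2,4,6-trihydroxy-3-methyl-5-(3-phenylpropanoyl)phenyl]octanoate (both C4 epimers) | Cc1c(O)c(C(=O)CCc2ccccc2)c(O)c([C@H](CC(C)C)C(C(=O)C(C)C)C(=O)C(C)(C)C(=O)OC)c1O | intermediate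
12 | (S)-3-hydroxy-4,4,6,6-tetramethyl-2-{3-methyl-1-[2,4,6-trihydroxy-3-methyl-5-(3-phenylpropanoyl)phenyl]butyl}cyclohex-2-ene-1,5-dione | Cc1c(O)c(C(=O)CCc2ccccc2)c(O)c([C@H](CC(C)C)C2=C(O)C(C)(C)C(=O)C(C)(C)C2=O)c1O | target

Total step count: 6. Longest linear sequence: 5 steps (steps 2, 3, 4, 5, 6).

**Steps most likely to fail**

1. Step 6 (proposed new method). Intermolecular ester exchange, or loss of the isobutyryl group through enolisation of the aryl ester, may outrun the intramolecular transfer. The hindered methine of the polyanion may also resist deprotonation, so that the sequence stalls after the acyl shift. The fallback uses known chemistry, sets out from 3 and 5, and returns at 12. Commercial 2,4,6-trihydroxyacetophenone would be C-methylated four times (MeI, NaOMe, MeOH) to 2-acetyl-3-hydroxy-4,4,6,6-tetramethylcyclohex-2-ene-1,5-dione F1. Deacetylation in refluxing aqueous HCl would give syncarpic acid F2. Knoevenagel condensation with 5 (piperidine, then dilute acid) would give 2,2,4,4-tetramethyl-6-(3-methylbutylidene)cyclohexane-1,3,5-trione F3. An enantioselective Friedel–Crafts-type Michael addition of 3 to this acceptor, under the same class of bifunctional catalyst as in step 4, should then give 12 directly.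

2. Step 4. The singly activated enone may react too slowly with the acyl-deactivated phloroglucinol, O-alkylation may compete, or facial selectivity may be poor. The fallback sets out from 3 and 7 and returns at 8. An achiral base (DABCO, CH2Cl2) would give racemic 8 F4. Preparative chromatography on a chiral stationary phase would separate 8 from its (S)-enantiomer F5, which is set aside.

3. Step 5. A chelated phenol may be acylated, over-acylation may occur, or the para oxygen may be held in a cyclic hemiketal. The fallback places the isobutyryl group on carbon before the arene is attached; it sets out from 4 and returns at 11. Soft enolisation of 4 (MgBr2·OEt2, iPr2NEt, CH2Cl2) and C-acylation with 9 would give methyl 2,2,6-trimethyl-3,5-dioxoheptanoate F6. Knoevenagel condensation with 5 (piperidine, AcOH) would give methyl 2,2,7-trimethyl-4-(2-methylpropanoyl)-3-oxooct-4-enoate F7. Catalytic asymmetric Michael addition of 3 to this doubly activated acceptor should give 11, which is closed to 12 with KOtBu as in the second stage of step 6.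

**Further compounds**

F1 | step 6 | 2-acetyl-3-hydroxy-4,4,6,6-tetramethylcyclohex-2-ene-1,5-dione | CC(=O)C1=C(O)C(C)(C)C(=O)C(C)(C)C1=O
F2 | step 6 | 2,2,4,4-tetramethylcyclohexane-1,3,5-trione (syncarpic acid) | CC1(C)C(=O)CC(=O)C(C)(C)C1=O
F3 | step 6 | 2,2,4,4-tetramethyl-6-(3-methylbutylidene)cyclohexane-1,3,5-trione | CC(C)CC=C1C(=O)C(C)(C)C(=O)C(C)(C)C1=O
F4 | step 4 | racemic methyl 2,2,7-trimethyl-3-oxo-5-[2,4,6-trihydroxy-3-methyl-5-(3-phenylpropanoyl)phenyl]octanoate | Cc1c(O)c(C(=O)CCc2ccccc2)c(O)c(C(CC(C)C)CC(=O)C(C)(C)C(=O)OC)c1O
F5 | step 4 | methyl (5S)-2,2,7-trimethyl-3-oxo-5-[2,4,6-trihydroxy-3-methyl-5-(3-phenylpropanoyl)phenyl]octanoate | Cc1c(O)c(C(=O)CCc2ccccc2)c(O)c([C@@H](CC(C)C)CC(=O)C(C)(C)C(=O)OC)c1O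
F6 | step 5 | methyl 2,2,6-trimethyl-3,5-dioxoheptanoate | CC(C)C(=O)CC(=O)C(C)(C)C(=O)OC
F7 | step 5 | methyl 2,2,7-trimethyl-4-(2-methylpropanoyl)-3-oxooct-4-enoate | CC(C)CC=C(C(=O)C(C)C)C(=O)C(C)(C)C(=O)OC
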